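**Retrosynthetic overview**
1. Both benzene rings are bought: ring A as 3',4',5'-trimethoxyacetophenone 1 (its two free ring C–H bonds are equivalent), ring B as 3,4-dimethoxybenzoic acid 2.
2. Key C–O disconnection: aryl ester 3 ⇒ 1 + 2 by ortho C–H/O–H coupling, which puts the future ring oxygen O1 on C8a and joins the two halves.
3. 1,3-Diketone 4 ⇒ 3 by O→C acyl shift (makes C2–C3).
4. Pyran-4-one ⇒ 4 by the second C–O bond (O1–C2) through hemiketal 5 and loss of water, giving target 6.
5. Ring order: the pyranone is the only ring formed, and it is formed last.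

Assumption: the target is planar with no stereocentre or stereogenic axis, so "single enantiomer" is read as the achiral compound exactly as drawn.

**Step 1**
Reactants: 1 3',4',5'-trimethoxyacetophenone; 2 3,4-dimethoxybenzoic acid
Product: 3 6-acetyl-2,3,4-trimethoxyphenyl 3,4-dimethoxybenzoate
Conditions: [RuCl2(p-cymene)]2 (5 mol %), AgSbF6 (20 mol %), (NH4)2S2O8 (2 equiv), 1 in 1.5-fold excess, ClCH2CH2Cl, 100 °C
Reagents that add atoms: none
Why: Proposed new method: ketone-directed Ru(II)-catalysed dehydrogenative C(sp2)–H/O–H coupling of an aryl ketone with an arenecarboxylic acid, in which the cationic Ru(II) carboxylate binds the acetyl oxygen of 1, carboxylate-assisted metalation–deprotonation cleaves one of the two equivalent ring C–H bonds (so only one regioisomer is possible) to give a five-membered ruthenacycle, peroxodisulfate oxidises this to a Ru(IV) aryl carboxylate and C(aryl)–O reductive elimination releases ester 3 and Ru(II); the closest known reaction types are Ru(II)-catalysed ketone-directed ortho-C–H hydroxylation (via aryl trifluoroacetates) and Ru(II)/peroxodisulfate ortho-benzoxylation of anilides and benzamides with ArCO2H, neither of which pairs a ketone directing group with an arenecarboxylic acid.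

**Step 2**
Reactants: 3 6-acetyl-2,3,4-trimethoxyphenyl 3,4-dimethoxybenzoate
Product: 4 1-(3,4-dimethoxyphenyl)-3-(2-hydroxy-3,4,5-trimethoxyphenyl)propane-1,3-dione
Conditions: KOH (powdered, 3 equiv), pyridine, 50 °C; then cold 1 M HCl
Reagents that add atoms: none
Why: Baker–Venkataraman rearrangement, in which the acetyl enolate attacks the neighbouring aryl ester carbonyl through a six-membered cyclic alkoxide that collapses to the stable phenoxide/β-diketonate; this intramolecular Claisen acyl transfer is routine for polymethoxylated 2-acyloxyacetophenones and leaves the methyl ethers untouched.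

**Step 3**
Reactants: 4 1-(3,4-dimethoxyphenyl)-3-(2-hydroxy-3,4,5-trimethoxyphenyl)propane-1,3-dione
Product: 6 2-(3,4-dimethoxyphenyl)-6,7,8-trimethoxy-4H-chromen-4-one (target), via cyclic hemiketal 5 (not isolated)
Conditions: conc. H2SO4 (cat.), AcOH, 100 °C, 1 h
Reagents that add atoms: none
Why: Acid-catalysed cyclodehydration (closing step of the Baker–Venkataraman flavone synthesis), in which the phenol adds to the protonated distal carbonyl to form the O1–C2 bond in racemic hemiketal 5, whose only stereocentre is lost on elimination of water to the conjugated pyran-4-one; there is no 5-OMe, so chelation-assisted demethylation is not a concern.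

**Compound list**
1 | 1-(3,4,5-trimethoxyphenyl)ethan-1-one (3',4',5'-trimethoxyacetophenone) | CC(=O)c1cc(OC)c(OC)c(OC)c1 | starting material
2 | 3,4-dimethoxybenzoic acid (veratric acid) | OC(=O)c1ccc(OC)c(OC)c1 | starting material
3 | 6-acetyl-2,3,4-trimethoxyphenyl 3,4-dimethoxybenzoate | CC(=O)c1cc(OC)c(OC)c(OC)c1OC(=O)c1ccc(OC)c(OC)c1 | intermediate
4 | 1-(3,4-dimethoxyphenyl)-3-(2-hydroxy-3,4,5-trimethoxyphenyl)propane-1,3-dione | COc1ccc(C(=O)CC(=O)c2cc(OC)c(OC)c(OC)c2O)cc1OC | intermediate
5 | 2-(3,4-dimethoxyphenyl)-2-hydroxy-6,7,8-trimethoxy-2,3-dihydro-4H-chromen-4-one (racemic cyclic hemiketal, not isolated) | COc1ccc(C2(O)CC(=O)c3cc(OC)c(OC)c(OC)c3O2)cc1OC | intermediate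
6 | 2-(3,4-dimethoxyphenyl)-6,7,8-trimethoxy-4H-chromen-4-one (achiral, no stereodescriptors) | COc1ccc(-c2cc(=O)c3cc(OC)c(OC)c(OC)c3o2)cc1OC | target

**Total step count:** 3
**Longest linear sequence:** 3 (1 → 3 → 4 → 6)

**Steps most likely to fail, in order of risk**

Step 1 (the proposed new coupling). The acetyl group is a weak director and the C–H bond to be cleaved is flanked by a methoxy group. A second aroyloxylation at the other ortho position is possible, which the excess of 1 is meant to suppress. Peroxodisulfate could also oxidise or decarboxylate the electron-rich partners. The fallback uses known chemistry only, sets out from 1 and comes back to the route at 6. Electrophilic ring iodination of 1 (NIS, cat. CF3CO2H, MeCN, rt; the only free ring positions are the two equivalent ones) gives 1-(2-iodo-3,4,5-trimethoxyphenyl)ethan-1-one F1. Crossed Claisen condensation of F1 with commercial methyl 3,4-dimethoxybenzoate (NaH, THF, reflux) gives 1-(3,4-dimethoxyphenyl)-3-(2-iodo-3,4,5-trimethoxyphenyl)propane-1,3-dione F2. Copper-catalysed intramolecular Ullmann-type O-arylation of the enolate of F2 (CuI, 1,10-phenanthroline, K2CO3, DMF, 110 °C) closes the pyranone and gives 6. In this fallback the aryl C–O bond comes from a C–I bond and the ring oxygen from the diketone enol.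

Step 2. Hydroxide may cleave the hindered aryl ester instead of promoting the acyl shift. The fallback sets out from 3 and comes back at 6. Deliberate saponification of 3 (KOH, MeOH/H2O, rt; then HCl) gives 1-(2-hydroxy-3,4,5-trimethoxyphenyl)ethan-1-one F3, with 2 recovered. Claisen–Schmidt condensation of F3 with commercial 3,4-dimethoxybenzaldehyde (KOH, EtOH, rt) gives (E)-3-(3,4-dimethoxyphenyl)-1-(2-hydroxy-3,4,5-trimethoxyphenyl)prop-2-en-1-one F4. Oxidative cyclisation of F4 (I2 cat., DMSO, 130 °C) gives 6. The C2–C3 bond then comes from an aldol condensation and the ring closes by oxidative oxa-Michael addition instead of dehydration.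

Step 3. This is the least risky step; possible problems are partial ether cleavage or ring sulfonation in hot acid, or a stalled hemiketal. The fallback sets out from 3 and comes back at 6, replacing steps 2 and 3 together and avoiding strong acid. α-Bromination of the acetyl group of 3 (CuBr2, EtOAc/CHCl3, reflux) gives 6-(2-bromoacetyl)-2,3,4-trimethoxyphenyl 3,4-dimethoxybenzoate F5. Triphenylphosphine (MeCN, rt) converts F5 into {2-[2-(3,4-dimethoxybenzoyloxy)-3,4,5-trimethoxyphenyl]-2-oxoethyl}triphenylphosphonium bromide F6. Aqueous Na2CO3/CH2Cl2 then gives the stabilised ylide 1-[2-(3,4-dimethoxybenzoyloxy)-3,4,5-trimethoxyphenyl]-2-(triphenyl-λ5-phosphanylidene)ethan-1-one F7 (not isolated). On warming in toluene F7 undergoes intramolecular Wittig olefination of the ester carbonyl and gives 6 directly.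

**Further compounds**
F1 | step 1 | 1-(2-iodo-3,4,5-trimethoxyphenyl)ethan-1-one | CC(=O)c1cc(OC)c(OC)c(OC)c1I
F2 | step 1 | 1-(3,4-dimethoxyphenyl)-3-(2-iodo-3,4,5-trimethoxyphenyl)propane-1,3-dione | COc1ccc(C(=O)CC(=O)c2cc(OC)c(OC)c(OC)c2I)cc1OC
F3 | step 2 | 1-(2-hydroxy-3,4,5-trimethoxyphenyl)ethan-1-one | CC(=O)c1cc(OC)c(OC)c(OC)c1O
F4 | step 2 | (E)-3-(3,4-dimethoxyphenyl)-1-(2-hydroxy-3,4,5-trimethoxyphenyl)prop-2-en-1-one | COc1ccc(/C=C/C(=O)c2cc(OC)c(OC)c(OC)c2O)cc1OC
F5 | step 3 | 6-(2-bromoacetyl)-2,3,4-trimethoxyphenyl 3,4-dimethoxybenzoate | O=C(CBr)c1cc(OC)c(OC)c(OC)c1OC(=O)c1ccc(OC)c(OC)c1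
F6 | step 3 | {2-[2-(3,4-dimethoxybenzoyloxy)-3,4,5-trimethoxyphenyl]-2-oxoethyl}triphenylphosphonium bromide | [Br-].O=C(C[P+](c1ccccc1)(c1ccccc1)c1ccccc1)c1cc(OC)c(OC)c(OC)c1OC(=O)c1ccc(OC)c(OC)c1
F7 | step 3 | 1-[2-(3,4-dimethoxybenzoyloxy)-3,4,5-trimethoxyphenyl]-2-(triphenyl-λ5-phosphanylidene)ethan-1-one | O=C(C=P(c1ccccc1)(c1ccccc1)c1ccccc1)c1cc(OC)c(OC)c(OC)c1OC(=O)c1ccc(OC)c(OC)c1
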